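The route rests on a single disconnection: cutting the C1–C10 bond of ring A while re-joining C3 to C8 folds the decalin into a bicyclo[2.2.2]octenyl vinyl carbinol, the adduct of oxidised 4-methylsyringol and an acrylic acid unit. The key step, an anionic oxy-Cope shift, forms C1–C10, creates the quaternary methyl-bearing C10, closes ring A cis onto ring B and releases the C3 carbonyl and the C8 enol ether together; it exploits the vicinal C3/C4 oxygens of ring A, the C8 oxygen and C7 carbon of ring B and the C10 methyl. Its precursor is the endo C7 N-methoxy-N-methylamide (in place of an ester) of that carbinol, made as one enantiomer through a camphorsultam.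

Key step: step 5

Numbering: atom numbers are those of the target (eudesmane numbering), also for the bicyclic compounds; β means the face of the C10 methyl group.
Assumption: the face bias of the sultam in the uncatalysed cycloaddition is taken to be small and of unknown sense, so 7 is the diastereomer drawn, obtained by separation; if it is the minor one, the antipodal sultam is used with no other change.

Step 1
Reactants: 1 (1S,2R)-bornane-10,2-sultam; 2 acryloyl chloride
Product: 4 N-acryloyl-(1S,2R)-bornane-10,2-sultam, via sodium sultamide 3 (not isolated)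
Conditions: NaH, toluene, 0 °C → rt; then 2, CuCl (cat.), 0 °C → rt
Reagents that add atoms: none
Why: N-acylation of the sodium sulfonamide anion by the acid chloride (nucleophilic acyl substitution), with CuCl suppressing polymerisation and no stereocentre involved.

Step 2
Reactants: 5 2,6-dimethoxy-4-methylphenol; 4 N-acryloyl-(1S,2R)-bornane-10,2-sultam
Product: 7 endo cycloadduct (N-acyl sultam of the bicyclic keto ketal), via dienone 6 (not isolated)
Conditions: PhI(OAc)2, MeOH–CH2Cl2, 0 °C → rt, 5 added slowly to 4 and the oxidant; then separation of the two endo diastereomers (chromatography, crystallisation)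
Reagents that add atoms: methanol (CO)
Why: Oxidative dearomatisation in methanol gives the 6,6-dimethoxy dienone 6, which should be trapped before it dimerises in a Diels–Alder reaction with the usual "ortho" orientation (acyl-bearing carbon bonds to the methoxylated diene terminus) and endo preference, fixing C7 relative to both bridgeheads, while the sultam turns the two mirror-image endo series into separable diastereomers.

Step 3
Reactants: 7 endo cycloadduct
Product: 8 endo N-methoxy-N-methylamide of the bicyclic keto ketal
Conditions: MeNHOMe·HCl, AlMe3, CH2Cl2, 0 → 40 °C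
Reagents that add atoms: N,O-dimethylhydroxylamine hydrochloride (CNOC.Cl)
Why: Aminolysis of the N-acyl sultam by the aluminium amide formed from AlMe3 and the amine salt should transfer the acyl group cleanly, since the sultam has no second carbonyl to compete and the ketone is hindered and cannot enolise, so C7 is untouched.

Step 4
Reactants: 8 endo amide keto ketal; 9 vinylmagnesium bromide
Product: 10 bicyclo[2.2.2]octenyl vinyl carbinol (vinyl syn to the C9=C10 bridge)
Conditions: THF, −78 → −40 °C; aq. work-up
Reagents that add atoms: none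
Why: Grignard 1,2-addition to the α,α′-dialkoxy ketone is much faster at low temperature than attack on the N-methoxy-N-methylamide, and the nucleophile should enter from the side of the C9=C10 bridge, which is less encumbered than the ethano bridge, setting the carbinol centre with the vinyl group syn to that alkene.

Step 5
Reactants: 10 vinyl carbinol
Product: 13 cis-decalin (C3 ketone; C4 dimethyl ketal; C8 methyl enol ether; 7β-amide), via potassium alkoxide 11 (not isolated), via potassium enolate 12 (not isolated)
Conditions: KH, 18-crown-6, THF, 0 °C → rt; then AcOH, −78 °C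
Reagents that add atoms: none
Why: KH deprotonates the tertiary alcohol and the crown ether frees alkoxide 11, in which the array C1=C2–C3(O−)–C8–C9=C10 is held boat-like by the bicycle, so the [3,3] sigmatropic shift forms C1–C10, breaks the C3–C8 bridge bond and gives enolate 12, protonated to 13 on quenching. The closest known reaction type is this very one, the anionic oxy-Cope rearrangement of bicyclo[2.2.2]octenyl vinyl carbinols to cis-fused decalins. Ring A (C1, C2, C3, C4, C5, C10) closes as a six-membered carbocycle through the new C1–C10 σ-bond of the pericyclic event, with C3–C4–C5 as the pre-existing tether. The single new stereocentre, quaternary C10, is controlled by the bicycle: C1 can only reach the face of C9=C10 that faces the C3–C4 bridge, which puts the methyl group cis to H5 and to the endo C7 substituent. The step must win against base-mediated side reactions, and this is secured by the vinyl group lying syn to C9=C10 (step 4), by the endo amide that the alkoxide cannot reach, and by relief of bicyclic strain together with formation of a delocalised enolate.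

Step 6
Reactants: 13 cis-decalin keto ketal enol ether
Product: 15 4-hydroxy-Δ4-3,8-dione (diosphenol) 7β-amide, via keto ketal 14 (not isolated)
Conditions: 3 M aq. HCl, THF, 45 °C
Reagents that add atoms: water (O)
Why: Aqueous acid should hydrolyse the enol ether at once and then the carbonyl-deactivated ketal, the latter pulled forward by tautomerisation of the 3,4-dione to the conjugated C4 enol, which removes the C5 stereocentre on purpose, while C7, now between two carbonyls, keeps or settles into the equatorial 7β configuration.

Step 7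
Reactants: 15 diosphenol triketone
Product: 16 8β-hydroxy diosphenol 7β-amide
Conditions: LiBH(s-Bu)3 (2.3 equiv), THF, −78 °C; non-oxidative aq. work-up
Reagents that add atoms: none
Why: The first hydride equivalent turns the acidic enol into its lithium salt, which shields the ring A carbonyl, and the bulky trialkylborohydride should then reduce the saturated C8 ketone along the equatorial trajectory on the α-face, away from the axial 10β-methyl group, giving the axial 8β-alcohol cis to the C7 substituent (sterically controlled ketone reduction).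

Step 8
Reactants: 16 8β-hydroxy diosphenol
Product: 17 C4 enol triflate of the 3-ketone (C4=C5)
Conditions: PhNTf2, Et3N, DMAP (cat.), CH2Cl2, 0 °C → rt
Reagents that add atoms: N-phenylbis(trifluoromethanesulfonimide) (O=S(=O)(N(c1ccccc1)S(=O)(=O)C(F)(F)F)C(F)(F)F)
Why: O-Sulfonylation of the acidic enol with this mild triflating agent, which should leave the hindered secondary alcohol alone, fixes the C4=C5 position as the vinyl triflate of an α-diketone.

Step 9
Reactants: 17 enol triflate alcohol
Product: 18 8β-O-triethylsilyl ether of 17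
Conditions: Et3SiOTf, 2,6-lutidine, CH2Cl2, −78 °C
Reagents that add atoms: triethylsilyl trifluoromethanesulfonate (CC[Si](CC)(CC)OS(=O)(=O)C(F)(F)F)
Why: Silylation of the axial C8 alcohol with a silyl triflate and a hindered pyridine base masks the oxygen for the organometallic and enolate steps that an acetate would not survive.

Step 10
Reactants: 18 silyl ether enol triflate
Product: 19 4-methyl-Δ4-3-one
Conditions: Pd(PPh3)4 (cat.), SnMe4, LiCl, DMF, 80 °C
Reagents that add atoms: tetramethylstannane (C[Sn](C)(C)C)
Why: Stille coupling, in which zerovalent palladium inserts into the electron-poor vinyl triflate, tin transfers a methyl group (LiCl assisting) and reductive elimination installs C15 on C4 without touching a stereocentre.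

Step 11
Reactants: 19 4-methyl enone
Product: 20 3β-allylic alcohol
Conditions: NaBH4, CeCl3·7H2O, MeOH, −78 °C
Reagents that add atoms: none
Why: Luche reduction should give clean 1,2-reduction of the enone with hydride entering axially on the α-face, opposite the 10β-methyl group, so that the pseudo-equatorial 3β-alcohol predominates, amide and silyl ether being inert.

Step 12
Reactants: 20 3β-allylic alcohol amide
Product: 22 C7 methyl ketone (3β-OH free), via magnesium hemiaminal 21 (not isolated)
Conditions: MeMgBr (4 equiv), THF, 0 °C → rt; aq. work-up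
Reagents that add atoms: methylmagnesium bromide (C[Mg]Br)
Why: Grignard addition to the N-methoxy-N-methylamide stops at the chelated hemiaminal 21, which collapses to the methyl ketone only on work-up, so no tertiary alcohol should form, while the C3 hydroxyl travels as its magnesium alkoxide and C7 is not epimerised.

Step 13
Reactants: 22 methyl ketone alcohol
Product: 23 3β-isobutyrate
Conditions: i-PrCOCl, pyridine, DMAP (cat.), CH2Cl2, 0 °C
Reagents that add atoms: isobutyryl chloride (CC(C)C(=O)Cl)
Why: DMAP-catalysed acylation of the only free hydroxyl installs the isobutyrate with retention, since only the O–H bond reacts.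

Step 14
Reactants: 23 methyl ketone isobutyrate
Product: 25 C11 vinyl triflate (C11=C13), via potassium enolate 24 (not isolated)
Conditions: KN(SiMe3)2, THF, −78 °C; then N-(5-chloro-2-pyridyl)triflimide, −78 °C
Reagents that add atoms: N-(5-chloropyridin-2-yl)bis(trifluoromethanesulfonimide) (O=S(=O)(N(c1ccc(Cl)cn1)S(=O)(=O)C(F)(F)F)C(F)(F)F)
Why: Kinetic deprotonation by the bulky amide base should take a methyl proton and not the hindered C7 methine, and O-sulfonylation of enolate 24 then gives the terminal vinyl triflate with C7 intact (kinetic enol triflate formation).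

Step 15
Reactants: 25 vinyl triflate
Product: 26 methyl acrylate (C11=C13, C12 ester) with 8β-O-silyl ether
Conditions: Pd(OAc)2 (cat.), PPh3, CO (1 atm), MeOH, Et3N, DMF, 40 °C
Reagents that add atoms: carbon monoxide ([C-]#[O+]); methanol (CO)
Why: Palladium-catalysed alkoxycarbonylation of a vinyl triflate (oxidative addition, CO insertion, methanolysis of the acyl palladium) gives the α-substituted acrylate, and the hindered allylic isobutyrate on the tetrasubstituted alkene should ionise far more slowly than the triflate reacts.

Step 16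
Reactants: 26 silyl ether acrylate
Product: 27 8β-alcohol
Conditions: HF·pyridine, THF, 0 °C → rt
Reagents that add atoms: none
Why: Fluoride cleavage of the triethylsilyl ether under buffered, non-basic conditions should free the 8β-alcohol without touching the acrylate or the allylic ester.

Step 17
Reactants: 27 8β-alcohol
Product: 28 8β-acetate (Δ4 ene substrate)
Conditions: Ac2O, DMAP, pyridine, CH2Cl2, rt
Reagents that add atoms: acetic anhydride (CC(=O)OC(C)=O)
Why: DMAP-catalysed acetylation of the hindered axial alcohol proceeds with retention (only O–H reacts) under conditions too mild to move the β,γ-double bond of the acrylate into conjugation.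

Step 18
Reactants: 28 Δ4 alkene
Product: 29 methyl 8β-acetoxy-5α-hydroperoxy-3β-isobutyryloxyeudesma-4(15),11(13)-dien-12-oate (target)
Conditions: O2, tetraphenylporphyrin (cat.), visible light, CH2Cl2, 0 °C
Reagents that add atoms: dioxygen (O=O)
Why: Schenck ene reaction, in which singlet oxygen should attack the tetrasubstituted C4=C5 alkene on the α-face, opposite the 10β-methyl and 3β-acyloxy groups, and abstract hydrogen from the C15 methyl group (geminal to the ester-bearing allylic carbon and inherently favoured over ring methylene hydrogens), giving the 5α-hydroperoxide and the C4=C15 alkene while the electron-poor acrylate stays inert.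

Compound list
1 | (1S,2R)-bornane-10,2-sultam (2,10-camphorsultam, N on the exo face) | CC1(C)[C@@H]2CC[C@]13CS(=O)(=O)N[C@@H]3C2 | starting material
2 | acryloyl chloride | C=CC(=O)Cl | starting material
3 | sodium salt of 1 (not isolated) | CC1(C)[C@@H]2CC[C@]13CS(=O)(=O)[N-][C@@H]3C2.[Na+] | intermediate
4 | N-acryloyl-(1S,2R)-bornane-10,2-sultam | CC1(C)[C@@H]2CC[C@]13CS(=O)(=O)N(C(=O)C=C)[C@@H]3C2 | intermediate
5 | 2,6-dimethoxy-4-methylphenol (4-methylsyringol) | COc1cc(C)cc(OC)c1O | starting material
6 | 2,6,6-trimethoxy-4-methylcyclohexa-2,4-dien-1-one (not isolated) | COC1=CC(C)=CC(OC)(OC)C1=O | intermediate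
7 | endo cycloadduct: 1,3,3-trimethoxy-5-methyl-2-oxobicyclo[2.2.2]oct-5-ene with the N-sultam carbonyl on C7 (7S) pointing to the alkene bridge; bridgehead OMe carbon = future C8, ketone = C3, ketal = C4, methyl-bearing alkene carbon = C10 | CC1(C)[C@@H]2CC[C@]13CS(=O)(=O)N(C(=O)[C@H]4C[C@@H]5C(OC)(OC)C(=O)[C@@]4(OC)C=C5C)[C@@H]3C2 | intermediate
8 | endo (7S) N-methoxy-N-methylamide of the same bicyclic keto ketal | CON(C)C(=O)[C@H]1C[C@@H]2C(OC)(OC)C(=O)[C@@]1(OC)C=C2C | intermediate
9 | vinylmagnesium bromide | C=C[Mg]Br | starting material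
10 | vinyl carbinol of 8: tertiary alcohol at C3, vinyl syn to the C9=C10 bridge, amide endo | CON(C)C(=O)[C@H]1C[C@@H]2C(OC)(OC)[C@@](O)(C=C)[C@@]1(OC)C=C2C | intermediate
11 | potassium alkoxide of 10 (not isolated) | CON(C)C(=O)[C@H]1C[C@@H]2C(OC)(OC)[C@@]([O-])(C=C)[C@@]1(OC)C=C2C.[K+] | intermediate
12 | potassium C2=C3 enolate of 13 (not isolated) | CON(C)C(=O)[C@H]1C[C@@H]2C(OC)(OC)C([O-])=CC[C@]2(C)C=C1OC.[K+] | intermediate
13 | cis-decalin (5β-H, 10β-methyl): C3 ketone, C4 dimethyl ketal, C8 methyl enol ether (C8=C9), 7β-C(=O)N(OMe)Me | CON(C)C(=O)[C@H]1C[C@@H]2C(OC)(OC)C(=O)CC[C@]2(C)C=C1OC | intermediate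
14 | 3,8-diketone of the cis-decalin with C4 dimethyl ketal intact (not isolated) | CON(C)C(=O)[C@H]1C[C@@H]2C(OC)(OC)C(=O)CC[C@]2(C)CC1=O | intermediate
15 | 4-hydroxy-Δ4-3,8-dione (diosphenol), 10β-methyl, 7β-amide | CON(C)C(=O)[C@H]1CC2=C(O)C(=O)CC[C@]2(C)CC1=O | intermediate
16 | 8β-hydroxy-4-hydroxy-Δ4-3-one, 7β-amide | CON(C)C(=O)[C@H]1CC2=C(O)C(=O)CC[C@]2(C)C[C@H]1O | intermediate
17 | 4-triflyloxy-Δ4-3-one, 8β-OH, 7β-amide | CON(C)C(=O)[C@H]1CC2=C(OS(=O)(=O)C(F)(F)F)C(=O)CC[C@]2(C)C[C@H]1O | intermediate
18 | 8β-O-triethylsilyl ether of 17 | CON(C)C(=O)[C@H]1CC2=C(OS(=O)(=O)C(F)(F)F)C(=O)CC[C@]2(C)C[C@H]1O[Si](CC)(CC)CC | intermediate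
19 | 4-methyl-Δ4-3-one, 8β-OSiEt3, 7β-amide | CON(C)C(=O)[C@H]1CC2=C(C)C(=O)CC[C@]2(C)C[C@H]1O[Si](CC)(CC)CC | intermediate
20 | 3β-hydroxy-4-methyl-Δ4 alkene, 8β-OSiEt3, 7β-amide | CON(C)C(=O)[C@H]1CC2=C(C)[C@@H](O)CC[C@]2(C)C[C@H]1O[Si](CC)(CC)CC | intermediate
21 | bromomagnesium hemiaminal of 20 after methyl addition, C3 oxygen as magnesium alkoxide, hemiaminal carbon unspecified (not isolated) | CON(C)C(C)(O[Mg]Br)[C@H]1CC2=C(C)[C@@H](O[Mg]Br)CC[C@]2(C)C[C@H]1O[Si](CC)(CC)CC | intermediate
22 | 7β-acetyl compound: 3β-OH, 4-methyl-Δ4, 8β-OSiEt3 | CC(=O)[C@H]1CC2=C(C)[C@@H](O)CC[C@]2(C)C[C@H]1O[Si](CC)(CC)CC | intermediate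
23 | 3β-isobutyrate of 22 | CC(=O)[C@H]1CC2=C(C)[C@@H](OC(=O)C(C)C)CC[C@]2(C)C[C@H]1O[Si](CC)(CC)CC | intermediate
24 | potassium C11=C13 enolate of 23 (not isolated) | C=C([O-])[C@H]1CC2=C(C)[C@@H](OC(=O)C(C)C)CC[C@]2(C)C[C@H]1O[Si](CC)(CC)CC.[K+] | intermediate
25 | C11 vinyl triflate (C11=C13), 3β-isobutyrate, 8β-OSiEt3 | C=C(OS(=O)(=O)C(F)(F)F)[C@H]1CC2=C(C)[C@@H](OC(=O)C(C)C)CC[C@]2(C)C[C@H]1O[Si](CC)(CC)CC | intermediate
26 | methyl eudesma-4,11(13)-dien-12-oate with 3β-isobutyryloxy and 8β-OSiEt3 | C=C(C(=O)OC)[C@H]1CC2=C(C)[C@@H](OC(=O)C(C)C)CC[C@]2(C)C[C@H]1O[Si](CC)(CC)CC | intermediate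
27 | 8β-alcohol of 26 | C=C(C(=O)OC)[C@H]1CC2=C(C)[C@@H](OC(=O)C(C)C)CC[C@]2(C)C[C@H]1O | intermediate
28 | methyl 8β-acetoxy-3β-isobutyryloxyeudesma-4,11(13)-dien-12-oate | C=C(C(=O)OC)[C@H]1CC2=C(C)[C@@H](OC(=O)C(C)C)CC[C@]2(C)C[C@H]1OC(C)=O | intermediate
29 | methyl (3S,5S,7R,8R,10R)-8-acetoxy-5-hydroperoxy-3-isobutyryloxyeudesma-4(15),11(13)-dien-12-oate (3β, 5α, 7β-side chain, 8β, 10β-methyl) | C=C(C(=O)OC)[C@H]1C[C@@]2(OO)C(=C)[C@@H](OC(=O)C(C)C)CC[C@]2(C)C[C@H]1OC(C)=O | target

Total step count: 18. Longest linear sequence: 18 steps (1 to 29; phenol 5 enters at step 2).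

Steps most likely to fail

Step 2. Dimerisation of dienone 6 may outrun cycloaddition with the bulky dienophile used in small excess, and a weak face bias may make the separation of the two endo diastereomers wasteful. Fallback, from 5 back to 8: phenol 5 is oxidised with PhI(OAc)2 in methanol in the presence of a large excess of methyl acrylate, which should give the racemic endo methyl ester F1. LiOH in aqueous THF gives the racemic acid F2. Crystallisation with 1-phenylethylamine gives the ammonium salt F3 of the wanted enantiomer (the amine is taken as the enantiomer that makes this salt the less soluble one). Dilute HCl frees the resolved acid F4, and 1,1'-carbonyldiimidazole followed by MeNHOMe·HCl gives 8.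

Step 7. Hydride may also be delivered to the ring A carbonyl, or attack on C8 may lose its face selectivity, while the enol is present. Fallback, from 15 back to 19: the enol of 15 is sulfonylated first with PhNTf2 and Et3N to the enol triflate dione F5. Stille methylation (Pd(PPh3)4, SnMe4, LiCl) gives the 4-methyl enedione F6. One equivalent of LiBH(s-Bu)3 at −78 °C should then reduce the saturated C8 ketone in preference to the hindered conjugated one, giving the 8β-hydroxy enone F7, and silylation with Et3SiOTf and 2,6-lutidine gives 19.

Step 5. The alkoxide may fragment, or the strongly basic medium may degrade the N-methoxy amide (loss of formaldehyde, epimerisation) faster than the sigmatropic shift proceeds. Fallback, from 10 back to 13: the carbinol is silylated (Me3SiOTf, Et3N) to the trimethylsilyl ether F8, which is heated in o-dichlorobenzene (about 180 °C, sealed tube) so that the neutral siloxy-Cope rearrangement gives the trimethylsilyl enol ether F9. Bu4NF buffered with AcOH then cleaves the silicon–oxygen bond to give 13.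

Further compounds
F1 | step 2 | racemic endo methyl 1,3,3-trimethoxy-5-methyl-2-oxobicyclo[2.2.2]oct-5-ene-7-carboxylate (one enantiomer drawn) | COC(=O)[C@H]1C[C@@H]2C(OC)(OC)C(=O)[C@@]1(OC)C=C2C
F2 | step 2 | racemic endo 1,3,3-trimethoxy-5-methyl-2-oxobicyclo[2.2.2]oct-5-ene-7-carboxylic acid (one enantiomer drawn) | OC(=O)[C@H]1C[C@@H]2C(OC)(OC)C(=O)[C@@]1(OC)C=C2C
F3 | step 2 | 1-phenylethylammonium salt of the (7S) acid (the amine, a single enantiomer, is drawn without its configuration) | CC([NH3+])c1ccccc1.[O-]C(=O)[C@H]1C[C@@H]2C(OC)(OC)C(=O)[C@@]1(OC)C=C2C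
F4 | step 2 | resolved (7S) endo acid, single enantiomer | OC(=O)[C@H]1C[C@@H]2C(OC)(OC)C(=O)[C@@]1(OC)C=C2C
F5 | step 7 | 4-triflyloxy-Δ4-3,8-dione, 7β-amide | CON(C)C(=O)[C@H]1CC2=C(OS(=O)(=O)C(F)(F)F)C(=O)CC[C@]2(C)CC1=O
F6 | step 7 | 4-methyl-Δ4-3,8-dione, 7β-amide | CON(C)C(=O)[C@H]1CC2=C(C)C(=O)CC[C@]2(C)CC1=O
F7 | step 7 | 8β-hydroxy-4-methyl-Δ4-3-one, 7β-amide | CON(C)C(=O)[C@H]1CC2=C(C)C(=O)CC[C@]2(C)C[C@H]1O
F8 | step 5 | trimethylsilyl ether of carbinol 10 | CON(C)C(=O)[C@H]1C[C@@H]2C(OC)(OC)[C@@](O[Si](C)(C)C)(C=C)[C@@]1(OC)C=C2C
F9 | step 5 | C2=C3 trimethylsilyl enol ether of 13 | CON(C)C(=O)[C@H]1C[C@@H]2C(OC)(OC)C(O[Si](C)(C)C)=CC[C@]2(C)C=C1OC
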